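(The data come from a simulation from invented constants; noise was put on by code.)

The beta run is slow: after 60.0 s it still holds 64.2% of its starting material, yet we must reckon out to 2.0 min, so we need a clock that carries across flasks. Take c(free catalyst) times time, 20.0 mM·min for red and 40.0 mM·min for ochre, and call it the dose.

| flask | starting material | free catalyst | remark | time |
|---|---|---|---|---|
| beta | 0.20 M | 12 mM | run made earlier |  |
| alpha | 0.20 M | 13 mM | run made earlier |  |
| delta | 0.20 M | 18 mM | run made earlier |  |
| red | 0.20 M | 10 mM |  | 2.0 min |
| ochre | 0.20 M | 20 mM |  | 2.0 min |

| run | time / s | target / % | starting material / % | over-reaction product / % | catalyst intermediate / % |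
|---|---|---|---|---|---|
| beta | 12.0 | 7.5 | 90.2 | 1.9 | 0.3 |
| beta | 25.0 | 16.0 | 85.2 | 1.8 | 0 |
| beta | 40.0 | 22.1 | 73.4 | 4.4 | 1.2 |
| beta | 50.0 | 24.1 | 70.4 | 7.0 | 0 |
| beta | 60.0 | 28.0 | 64.2 | 8.9 | 0.8 |
| alpha | 12.0 | 9.2 | 91.2 | 0.3 | 0 |
| alpha | 25.0 | 16.5 | 82.8 | 1.0 | 0 |
| alpha | 40.0 | 24.5 | 72.4 | 5.1 | 0 |
| alpha | 50.0 | 26.2 | 68.3 | 6.5 | 1.7 |
| alpha | 60.0 | 28.5 | 61.5 | 10.9 | 0 |
| delta | 12.0 | 10.9 | 87.0 | 0.2 | 0 |
| delta | 25.0 | 21.1 | 75.4 | 3.0 | 0.7 |
| delta | 40.0 | 28.0 | 63.7 | 9.1 | 0 |
| delta | 50.0 | 31.3 | 55.2 | 10.4 | 0 |
| delta | 60.0 | 32.1 | 50.6 | 15.9 | 0.1 |

(readings scatter by 1 percentage point)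

- which of these there is most of at the end, counted by the starting material in it, red (over-reaction product / target / catalyst intermediate / starting material)
- which of these there is most of at the end, counted by the starting material in it, ochre (over-reaction product / target / catalyst intermediate / starting material)
- final amount of the leader among these, as a percentage of the starting material charged, in red
- final amount of the leader among these, as a percentage of the starting material charged, in ochre

Here are three readings with their doses, each giving starting material, target and over-reaction product:

- beta at 60.0 s: dose 12.0 mM·min; 64.2%, 28.0%, 8.9%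
- delta at 40.0 s: dose 12.0 mM·min; 63.7%, 28.0%, 9.1%
- delta at 60.0 s: dose 18.0 mM·min; 50.6%, 32.1%, 15.9%

The top two lines are different flasks at one dose. Their starting material differs by 0.5 percentage points and their over-reaction product by 0.2 points, both inside the scatter of 1 point, and target reads the same. So we read composition against dose.

We extrapolate from the third line, delta at its last reading. If starting material falls pseudo-first-order in dose, its logarithm scales with dose, which gives 46.9% for red and 22.0% for ochre.

For target, suppose both steps ran equally fast per dose: target would then be −A·ln A, with A the fraction of starting material left. The third line reads 0.931 of that, and we carry this factor as a small correction. Red then has 33.1% target and 20.0% over-reaction product, so starting material leads. Ochre has 31.0% target and 47.0% over-reaction product, which leads.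

The forecast, “with both steps catalysed”, names starting material for red at 47.5% and over-reaction product for ochre at 45%, the same leaders as ours, and its ochre figure is lower than ours.

    catalyst intermediate → free catalyst + target (k = 4.50 s⁻¹)
    free catalyst + target → free catalyst + over-reaction product (k = 0.720 M⁻¹ s⁻¹)
    starting material + free catalyst ⇌ catalyst intermediate (K = 450 M⁻¹, k = 0.640 M⁻¹ s⁻¹)

In red the leader is starting material, at 47.1%. In ochre the leader is over-reaction product, at 47.5%. In ochre's opening minute starting material fed target, and at 1.00 min ochre held 47.1% starting material, 33.8% target and 18.9% over-reaction product, the state red reached at the same dose; over its second minute target fed over-reaction product, which rose to 47.5% while target slipped to 30.4%. The neighbour charged with 0.017 M free catalyst has dose 34.0 mM·min, which reckons to 27.6% starting material, and it holds 27.7%, beside 32.9% target and 39.4% over-reaction product.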